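In a one-step world, with J always at hand, the turnover time R = [D]/rate stays constant: it is the inverse of a pseudo-first-order constant. These runs break that.

common to all: J 3.5 mM (held)
- grey: D 22 mM; the very flask that is asked about, followed so far
- amber: D 11 mM; run made earlier
- flask: D 22 mM; time 6.0 h

| grey: time / h | grey: X / % | amber: time / h | amber: X / % |
|---|---|---|---|
| 0.500 | 3 | 0.417 | 2 |
| 1.00 | 6 | 1.33 | 17 |
| 1.50 | 11 | 2.00 | 23 |
| 2.00 | 17 | 3.00 | 36 |
| 2.50 | 18 | 5.00 | 58 |
| 3.00 | 25 | 6.00 | 64 |

(standard deviation of a reading: 2 percentage points)
- at the start none of J is in solution
- east: doubling the transfer coefficient of J, all else as stated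
- south: doubling the saturation concentration of J, all else as stated
* how much X there is at 6.0 h, in percent of the D charged
* the change that raises the amount of X at 6.0 h, in percent of the D charged most ("none" if none brings more than 2 percentage points) (east / south / none)
* amount of X at 6.0 h, in percent of the D charged, after east

Between its readings at 1.00 h and 3.00 h, the grey run gives R = 8.89 h at [D] near 18.6 mM. The amber run reads 5.59 h near 6.87 mM, which is shorter. J has to cross into solution first, and if what crosses into solution equals what D uses, R is a straight line in [D]: a fixed part plus [D]/S. The two readings give S = 3.55 mM h⁻¹, my reading of the supply ceiling, the rate at which J crosses into solution holding none, and it carries the scatter of those readings. The fixed part is 3.66 h.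

I draw the grey curve. It starts flat, since no J is dissolved, and its straight stretch runs back to a knee at 0.368 h. At 3.00 h the reading leaves [D] = 16.5 mM, so R = 8.31 h. Holding that R, the curve bends gently to 47.7% at 6.0 h. Taking R at 11.0 mM from the knee, east gives 66.1%. For south I divide the R of the present flask at that [D] by two and get 81.1%, which is more.

The forecast says 49% (44% to 54%), a little above mine, and south. For east it says 63%, below mine: “East halves only the transfer term”.

The flask gives 47.3%, south as best with 31 percentage points against 23 points, and 70.1% after east.

    J ⇌ G, rate k1*(csat - [G]) (kL = 0.0125 min⁻¹)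
    D + G → X (k = 3.36 L mol⁻¹ min⁻¹)
    X ⇌ E (K = 0.120, k = 0.00445 min⁻¹)
    G → Q (k = 0.00258 min⁻¹)

Part of what holds X at 47.3% is the pace of the crossing of J to G, together with the hour of reading: with the crossing fast X stands at 88.0%, and ten times later at 89.3%. For the neighbour charged with 37 mM of D, the ceiling as I read it gives R = 14.1 h, so about 32.9% from the knee. That flask gives 32.3%.

The data are calculated for an exercise; scatter was added.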